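The runs were computed on assumed constants, noise included.

At late times in the north run, at 2.50 h, substrate reads 2% and homo dimer 74%, so 24.0% of the charge is product or on its way to it.

- north: substrate 0.040 M; run made earlier
- flask: substrate 0.020 M; time 12 h

north run (percent of the substrate charged)

| time / h | product / % | homo dimer / % | substrate / % |
|---|---|---|---|
| 0.133 | 4 | 39 | 54 |
| 0.333 | 5 | 58 | 33 |
| 0.667 | 9 | 68 | 19 |
| 1.00 | 13 | 70 | 13 |
| 1.33 | 16 | 74 | 3 |
| 2.00 | 18 | 73 | 3 |
| 2.50 | 21 | 74 | 2 |

(each reading ± 2 percentage points)

- in percentages every species weighs as the substrate in it: one homo dimer counts as two
- steps under discussion: 2 substrate -> homo dimer; substrate <-> intermediate; intermediate -> product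

* amount of product in the flask at 12 h, in percent of the substrate charged
* amount of homo dimer in the flask at 12 h, in percent of the substrate charged

We take substrate to leave by two ways: in pairs to homo dimer, with a rate per unit of substrate that follows its amount, and singly through the intermediate to product, with a rate per unit that does not. Call x the split number (a selectivity factor): the rate to homo dimer over the rate to product at the full charge, so x follows the charge. With some fraction of the charge remaining, product takes this share of what leaves:

share now = 1 / (1 + x · fraction remaining)

For a first try, we put in the mean fraction, 0.5. The north share then gives x = 6.33, the flask with 0.020 M against 0.040 M gets 3.17, and its product share is 38.7%.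

The weak link is that mean fraction, since the share curve bends. Averaged over the whole fall of the substrate, the rule becomes:

end share = ln(1 + x) / x

Trying 10 in the north run gives back a split number, rate to homo dimer over rate to product at the full charge, of 9.99. The flask then has x = 5.00 and an end share of 35.9%, so the first try stood 2.8 percentage points higher. We commit to that product and 64.1% homo dimer, taking 12 h as long enough.

The forecast says product 38% (32% to 45%) and homo dimer 61% (54% to 67%), using the same end-share rule, and adds: “Reversibility may favour product slightly more”.

The flask gives 35.6% product and 64.4% homo dimer.

    2 substrate → homo dimer (k = 0.0170 M⁻¹ s⁻¹)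
    substrate ⇌ intermediate (K = 0.980, k = 1.50 × 10⁻⁴ s⁻¹)
    intermediate → product (k = 0.00120 s⁻¹)

At 1.20 h the flask held 59.3% homo dimer, 20.8% product, 17.5% substrate and 2.44% intermediate. By 6.00 h the flask's substrate was down to 1.01% and its intermediate to 0.125%, while homo dimer had risen to 64.3% and product to 34.5%. The neighbour flask with 0.050 M substrate has x = 12.5, which reckons to 20.8% product, and it holds 20.6%.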